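**Overview**

Numbering (cadinane, used for every compound): ring A = C1–C2–C3(OAc)–C4(C15 methyl)=C5–C6; ring B = C6–C7(=C11; C12 = CH2OCHO, C13 = CH3)–C8–C9(OAc)–C10(C14 methyl)–C1.
Retrosynthesis: after the three esters, the ring-B bond C6–C7 is cut and C4–C9 is redrawn. This is possible because the array C9(O)–C8–C7(=C11)–C6–C5=C4, which spans both rings of the cis-fused decalin, is the retron of an oxy-Cope rearrangement in which C7 was the central carbon of an allene and C4–C9 a bond of a bicyclo[2.2.2]octene. C8–C9 (acetylide plus ketone) and C4–C9 (dienolate alkylation) are cut next, leading to (S)-carvone and a five-carbon alkynyl oxirane.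
Forward: ring A is the carvone ring from start to finish. C4–C9 closes the bicyclo[2.2.2]octene, C8–C9 attaches the five-carbon piece (C7, C8, C11–C13), the alkynyl oxirane is reduced to an allene, and the rearrangement exchanges C4–C9 for C6–C7, so ring B appears cis-fused together with the C9 carbonyl, C4=C5 and C7=C11.
Stereochemistry: C1 is the stereocentre of (S)-carvone. On the rigid bicycle, C3 is set by hydride from the etheno side, C10 by hydrogenation steered by the C3 hydroxyl, and the C9 carbinol by acetylide attack from the etheno side. C6 (cis fusion) follows from the tether in the rearrangement; the C7=C11 geometry follows from the allene axis, itself set by anti-SN2' hydride opening of the (R)-oxirane; C9–OAc comes from axial hydride addition to the cis-decalinone.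

Key step: step 13

Remark: (S)-carvone, (R)-2-methylglycidol and dimethyl (1-diazo-2-oxopropyl)phosphonate are taken as purchased; the volatile C5 alkyne is handled only in solution.

**Route**

Step 1
Reactants: 1 (S)-carvone
Product: 2 (S)-10-chlorocarvone
Conditions: Ca(OCl)2, solid CO2, CH2Cl2/H2O, 0 °C
Reagents that add atoms: calcium hypochlorite, [Ca+2].[O-]Cl.[O-]Cl
Why: Hypochlorous acid released by carbonic acid attacks only the electron-rich isopropenyl alkene in an ene-type allylic chlorination (the enone alkene is too electron-poor), which should give the allylic chloride that becomes C9 and leave the carvone stereocentre untouched.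

Step 2
Reactants: 2 (S)-10-chlorocarvone
Product: 4 1-methyl-5-methylidenebicyclo[2.2.2]oct-7-en-2-one, via potassium dienolate 3 (not isolated)
Conditions: KOtBu, t-BuOH/THF, 0 °C to rt
Reagents that add atoms: none
Why: Reversible γ-deprotonation at C6 gives the extended dienolate, whose α-carbon C4 displaces the tethered allylic chloride (intramolecular SN2 enolate alkylation) to form C4–C9 and the bicyclo[2.2.2]octene, the new quaternary bridgehead being fixed by the C1 tether.

Step 3
Reactants: 4 1-methyl-5-methylidenebicyclo[2.2.2]oct-7-en-2-one
Product: 5 bicyclic C3 alcohol (OH over the C9–C10 bridge)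
Conditions: LiBH(s-Bu)3, THF, −78 °C; NaOH, H2O2 work-up
Reagents that add atoms: none
Why: Bulky borohydride reduction of the C3 ketone should occur from the side of the flat etheno bridge, because the opposite side is screened by a C9 hydrogen, so the new hydroxyl lies over the C9–C10 bridge.

Step 4
Reactants: 5 bicyclic C3 alcohol
Product: 6 C3,C9-diol with C10=C14 methylidene
Conditions: SeO2 (cat.), t-BuOOH, CH2Cl2, rt
Reagents that add atoms: selenium dioxide, O=[Se]=O; tert-butyl hydroperoxide, CC(C)(C)OO
Why: Selenium dioxide allylic oxidation (ene reaction, then [2,3] shift) of the exocyclic methylene can use only the C9 hydrogens, since the other allylic carbon is the bridgehead C1, so oxygen should enter at C9 with the alkene returned to C10=C14; the C9 configuration is irrelevant because it is oxidised next.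

Step 5
Reactants: 6 C3,C9-diol
Product: 7 C3-hydroxy C9 exo-methylene enone
Conditions: MnO2, CH2Cl2, rt
Reagents that add atoms: none
Why: Manganese dioxide oxidises only the allylic C9 carbinol, leaving the non-allylic C3 hydroxyl free to direct the next step.

Step 6
Reactants: 7 C3-hydroxy C9 exo-methylene enone
Product: 8 C3-hydroxy C9 ketone with C14 methyl over the etheno bridge
Conditions: [Ir(cod)(PCy3)(py)]PF6 (cat.), H2 (1 atm, stopped at one equivalent), CH2Cl2, 0 °C to rt
Reagents that add atoms: none
Why: In this hydroxyl-directed homogeneous hydrogenation the cationic iridium centre bound to the C3 hydroxyl sits between the C2–C3 and C9–C10 bridges and should deliver hydrogen to C10=C14 from that side, which sets C10 with its methyl over the etheno bridge while the undirected C5=C6 alkene is spared by limiting hydrogen.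

Step 7
Reactants: 8 C3-hydroxy C9 ketone
Product: 9 C3 triethylsilyl ether of the C9 ketone
Conditions: Et3SiCl, imidazole, DMF, 0 °C
Reagents that add atoms: chlorotriethylsilane, CC[Si](Cl)(CC)CC
Why: Routine silylation of the secondary alcohol, which also removes the β-alkoxide that could start a retro-aldol cleavage of C3–C4 in the basic steps ahead.

Step 8
Reactants: 10 (R)-2-methylglycidol
Product: 11 (S)-2-methyloxirane-2-carbaldehyde
Conditions: SO3·pyridine, DMSO, Et3N, CH2Cl2, 0 °C
Reagents that add atoms: none
Why: Parikh–Doering oxidation of the primary alcohol is non-acidic and keeps the oxirane, and the quaternary stereocentre has no α-hydrogen to lose (only the descriptor changes with the priorities); the volatile aldehyde is carried on in solution.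

Step 9
Reactants: 11 (S)-2-methyloxirane-2-carbaldehyde; 12 dimethyl (1-diazo-2-oxopropyl)phosphonate
Product: 13 (R)-2-ethynyl-2-methyloxirane
Conditions: K2CO3, MeOH, 0 °C to rt
Reagents that add atoms: dimethyl (1-diazo-2-oxopropyl)phosphonate (compound 12), CC(=O)C(=[N+]=[N-])P(=O)(OC)OC
Why: In this Ohira–Bestmann homologation, methanolysis of 12 gives the diazomethylphosphonate anion, which olefinates the aldehyde, loses nitrogen and rearranges to the terminal alkyne without touching the stereocentre.

Step 10
Reactants: 13 (R)-2-ethynyl-2-methyloxirane; 9 C3 triethylsilyl ether of the C9 ketone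
Product: 16 tertiary propargylic carbinol, via lithium acetylide 14 (not isolated), via dichlorocerium acetylide 15 (not isolated)
Conditions: n-BuLi, THF, −78 °C; anhydrous CeCl3, −78 °C; then 9, −78 to −40 °C; aq NH4Cl
Reagents that add atoms: none
Why: 1,2-Addition of the weakly basic organocerium acetylide to the hindered, enolisable C9 ketone forms C8–C9, and attack should come from the etheno side because the other side is blocked by the C3 silyloxy group lying parallel to the approach path, which places the alkynyl group syn to C5=C6 and the hydroxyl toward the C2–C3 bridge.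

Step 11
Reactants: 16 tertiary propargylic carbinol
Product: 18 allenyl diol, via dimethoxy(methyl)silyl ether 17 (not isolated)
Conditions: (IPr)CuCl (cat.; IPr = 1,3-bis(2,6-diisopropylphenyl)imidazol-2-ylidene), NaOtBu (cat.), (MeO)2MeSiH, toluene, 0 °C to rt; then K2CO3, MeOH
Reagents that add atoms: none
Why: In this copper hydride-catalysed SN2' reduction of a propargylic oxirane, hydrogen is delivered to C8 and the C11–O bond leaves anti to it, so the (R)-oxirane centre should be transferred to the allene axis (seen from C8 toward C11 with C9 up, methyl C13 left and C12 right), and methanolysis of the silylated alkoxide frees the C12 hydroxyl.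

Step 12
Reactants: 18 allenyl diol
Product: 19 allenyl carbinol with C12 tert-butyldiphenylsilyl ether
Conditions: t-BuPh2SiCl, imidazole, CH2Cl2, 0 °C
Reagents that add atoms: tert-butyl(chloro)diphenylsilane, CC(C)(C)[Si](Cl)(c1ccccc1)c1ccccc1
Why: Selective silylation of the primary alcohol, the crowded tertiary C9 carbinol staying free for the rearrangement.

Step 13
Reactants: 19 allenyl carbinol with C12 tert-butyldiphenylsilyl ether
Product: 22 cis-fused decalin C9 ketone, via potassium alkoxide 20 (not isolated), via potassium dienolate 21 (not isolated)
Conditions: KH, 18-crown-6, THF, 0 °C to rt; then AcOH, −78 °C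
Reagents that add atoms: none
Why: Proposed new method: KH/18-crown-6 turns the tertiary carbinol into the free potassium alkoxide 20, whose oxyanion weakens the adjacent C4–C9 bond so that the 1,5-diene C7=C8–C9–C4–C5=C6 undergoes a concerted, charge-accelerated [3,3] sigmatropic shift through the boat array fixed by the bicycle (C4–C9 breaks, C6–C7 forms), and the resulting dienolate 21 is protonated at C8 by the cold acid. The closest known reaction types are the anionic oxy-Cope rearrangement of 2-alkenylbicyclo[2.2.2]oct-5-en-2-ols to cis-fused decalinones and the thermal Cope rearrangement of 1,2,6-trienes, where the central allene carbon makes the new bond and the allene terminus is left as an alkylidene; an allenyl group as the migrating partner of the alkoxide-accelerated variant is the untested element. Ring B (C1–C6–C7–C8–C9–C10) closes by suprafacial bonding of C7 to C6 inside the six-membered boat transition state, a closure paid for by opening the bicyclo[2.2.2]octene, which at the same time releases ring A with its alkene moved to C4=C5. The only new stereocentre, C6, is set by the tether: C7 hangs from C9 and can reach C5=C6 solely on the side turned to the C9–C10 bridge, which forces H-6 cis to H-1, while C1, C3 and C10 are carried through unchanged. Because C7 stays doubly bonded to C11, the alkene geometry is read from the allene axis: the C11 substituent on the bonding side (methyl C13) ends cis to C6 and C12 cis to C8, so one allene epimer should give one alkene isomer. The step needs the allenyl group on the etheno side of C9 (secured in step 10 by attack opposite the C3 silyloxy group), a single allene configuration (step 11) and α-protonation of the dienolate (cold acetic acid); cyclisation of the alkoxide onto the allene and conjugation of the product are the side reactions to be held back by low temperature.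

Step 14
Reactants: 22 cis-fused decalin C9 ketone
Product: 23 C9 equatorial alcohol
Conditions: NaBH4, CeCl3·7H2O, MeOH, −78 °C
Reagents that add atoms: none
Why: In this Luche-type reduction under nearly neutral conditions (so the β,γ-unsaturated ketone is not conjugated), ring B should sit in the chair that keeps the C10 methyl equatorial and avoids allylic strain at C7=C11, and the small hydride adds axially from the open convex side to give the equatorial C9 alcohol trans to the C10 methyl.

Step 15
Reactants: 23 C9 equatorial alcohol
Product: 24 C3,C9-diol with C12 silyl ether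
Conditions: PPTS, MeOH, 0 °C to rt
Reagents that add atoms: none
Why: Mild acid-catalysed methanolysis removes the secondary triethylsilyl ether while the far more robust tert-butyldiphenylsilyl ether stays.

Step 16
Reactants: 24 C3,C9-diol with C12 silyl ether
Product: 25 C3,C9-diacetate with C12 silyl ether
Conditions: Ac2O, pyridine, DMAP (cat.), CH2Cl2, rt
Reagents that add atoms: acetic anhydride, CC(=O)OC(C)=O
Why: DMAP-catalysed acylation esterifies both secondary alcohols with retention at C3 and C9.

Step 17
Reactants: 25 C3,C9-diacetate with C12 silyl ether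
Product: 26 C3,C9-diacetate with free C12 alcohol
Conditions: HF·pyridine, pyridine, THF, 0 °C to rt
Reagents that add atoms: none
Why: Buffered fluoride desilylation frees the primary allylic alcohol under non-basic conditions, so the acetates should neither cleave nor migrate.

Step 18
Reactants: 26 C3,C9-diacetate with free C12 alcohol
Product: 27 CNP0262962.2
Conditions: acetic formic anhydride, pyridine, CH2Cl2, −20 to 0 °C
Reagents that add atoms: acetic formic anhydride, CC(=O)OC=O
Why: Mixed-anhydride formylation transfers the more electrophilic formyl group to the primary alcohol, and placing this labile ester last keeps it away from every basic or nucleophilic step.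

**Compound list**

1 | (S)-carvone | CC1=CC[C@@H](CC1=O)C(C)=C | starting material
2 | (S)-10-chlorocarvone, (5S)-5-(3-chloroprop-1-en-2-yl)-2-methylcyclohex-2-en-1-one | CC1=CC[C@@H](CC1=O)C(=C)CCl | intermediate
3 | potassium extended dienolate of 2 (O–C3=C4–C5=C6; not isolated) | [K+].[O-]C1=C(C)C=C[C@@H](C1)C(=C)CCl | intermediate
4 | 1-methyl-5-methylidenebicyclo[2.2.2]oct-7-en-2-one (C3 ketone; bridgeheads C4–CH3 and C1–H; bridges C2–C3, C5=C6, C9–C10(=C14H2); C1 as in carvone) | O=C1C[C@@H]2C=C[C@@]1(C)CC2=C | intermediate
5 | bicyclic alcohol, C3–OH over the C9–C10 bridge (anti to the etheno bridge) | O[C@H]1C[C@@H]2C=C[C@@]1(C)CC2=C | intermediate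
6 | C3,C9-diol with C10=C14 methylidene (C9 configuration uncontrolled and of no consequence) | O[C@H]1C[C@@H]2C=C[C@@]1(C)C(O)C2=C | intermediate
7 | C3-hydroxy enone, C9 ketone conjugated to C10=C14H2 | O[C@H]1C[C@@H]2C=C[C@@]1(C)C(=O)C2=C | intermediate
8 | C3-hydroxy C9 ketone, C10–H on the side of the C2–C3 bridge, C14 methyl over the etheno bridge | O[C@H]1C[C@@H]2C=C[C@@]1(C)C(=O)[C@H]2C | intermediate
9 | C3 triethylsilyl ether of 8 | CC[Si](CC)(CC)O[C@H]1C[C@@H]2C=C[C@@]1(C)C(=O)[C@H]2C | intermediate
10 | (R)-2-methylglycidol, (R)-(2-methyloxiran-2-yl)methanol | OC[C@]1(C)CO1 | starting material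
11 | (S)-2-methyloxirane-2-carbaldehyde | O=C[C@]1(C)CO1 | intermediate
12 | dimethyl (1-diazo-2-oxopropyl)phosphonate | CC(=O)C(=[N+]=[N-])P(=O)(OC)OC | starting material
13 | (R)-2-ethynyl-2-methyloxirane | C#C[C@]1(C)CO1 | intermediate
14 | lithium acetylide of 13 (not isolated) | [Li]C#C[C@]1(C)CO1 | intermediate
15 | dichlorocerium acetylide of 13 (not isolated) | Cl[Ce](Cl)C#C[C@]1(C)CO1 | intermediate
16 | tertiary propargylic carbinol: C9–OH toward the C2–C3 bridge, [(R)-2-methyloxiran-2-yl]ethynyl group on the etheno side of C9 | CC[Si](CC)(CC)O[C@H]1C[C@@H]2C=C[C@@]1(C)[C@@](O)(C#C[C@]3(C)CO3)[C@H]2C | intermediate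
17 | C12 dimethoxy(methyl)silyl ether of 18 (not isolated) | CC[Si](CC)(CC)O[C@H]1C[C@@H]2C=C[C@@]1(C)[C@@](O)(C=[C@@]=C(C)CO[Si](C)(OC)OC)[C@H]2C | intermediate
18 | allenyl diol C9(OH)–C8H=C7=C11(CH3)–C12H2OH; seen from C8 toward C11 with C9 up, methyl C13 left and C12 right | CC[Si](CC)(CC)O[C@H]1C[C@@H]2C=C[C@@]1(C)[C@@](O)(C=[C@@]=C(C)CO)[C@H]2C | intermediate
19 | C12 tert-butyldiphenylsilyl ether of 18 (free C9–OH) | CC[Si](CC)(CC)O[C@H]1C[C@@H]2C=C[C@@]1(C)[C@@](O)(C=[C@@]=C(C)CO[Si](c3ccccc3)(c3ccccc3)C(C)(C)C)[C@H]2C | intermediate
20 | potassium C9 alkoxide of 19 (not isolated) | [K+].CC[Si](CC)(CC)O[C@H]1C[C@@H]2C=C[C@@]1(C)[C@@]([O-])(C=[C@@]=C(C)CO[Si](c3ccccc3)(c3ccccc3)C(C)(C)C)[C@H]2C | intermediate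
21 | potassium dienolate C9(O–)=C8–C7=C11 of the cis-decalin (not isolated) | [K+].CC[Si](CC)(CC)O[C@H]1C[C@H]2[C@H](C)C([O-])=C/C(=C(/C)CO[Si](c3ccccc3)(c3ccccc3)C(C)(C)C)[C@H]2C=C1C | intermediate
22 | cis-fused decalin C9 ketone: C4=C5, C7=C11 with methyl C13 cis to C6 and C12 cis to C8, H-1 and H-6 cis, C3–OSiEt3, C12–OSiPh2t-Bu | CC[Si](CC)(CC)O[C@H]1C[C@H]2[C@H](C)C(=O)C/C(=C(/C)CO[Si](c3ccccc3)(c3ccccc3)C(C)(C)C)[C@H]2C=C1C | intermediate
23 | C9 alcohol of 22, hydroxyl equatorial and trans to the C10 methyl | CC[Si](CC)(CC)O[C@H]1C[C@H]2[C@H](C)[C@@H](O)C/C(=C(/C)CO[Si](c3ccccc3)(c3ccccc3)C(C)(C)C)[C@H]2C=C1C | intermediate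
24 | C3,C9-diol, C12 silyl ether kept | O[C@H]1C[C@H]2[C@H](C)[C@@H](O)C/C(=C(/C)CO[Si](c3ccccc3)(c3ccccc3)C(C)(C)C)[C@H]2C=C1C | intermediate
25 | C3,C9-diacetate, C12 silyl ether | CC(=O)O[C@H]1C[C@H]2[C@H](C)[C@@H](OC(C)=O)C/C(=C(/C)CO[Si](c3ccccc3)(c3ccccc3)C(C)(C)C)[C@H]2C=C1C | intermediate
26 | C3,C9-diacetate with free C12 alcohol | CC(=O)O[C@H]1C[C@H]2[C@H](C)[C@@H](OC(C)=O)C/C(=C(/C)CO)[C@H]2C=C1C | intermediate
27 | CNP0262962.2, the cis-fused cadina-4,7(11)-diene 3,9-diacetate 12-formate | CC(=O)O[C@H]1C[C@H]2[C@H](C)[C@@H](OC(C)=O)C/C(=C(/C)COC=O)[C@H]2C=C1C | target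

**Step count and risks**

Total: 18 steps. Longest linear sequence: 16 steps from (S)-carvone (steps 1–7, then 10–18); the oxirane fragment takes 2 steps (8–9).

Risk 1, step 13. The alkoxide may add to the allene (ring closure to a dihydrofuran) or the bicycle may fragment before the sigmatropic shift sets in, and base may conjugate the product. Fallback from 19 back to 22: the charge acceleration is given up and the reorganisation is run as the neutral thermal Cope rearrangement of a 1,2,6-triene, an established reaction in which the allene terminus likewise ends as the alkylidene, here in its equally established silyloxy-Cope form. Silylation of the tertiary hydroxyl (Me3SiOTf, 2,6-lutidine, CH2Cl2, −78 °C) would give the C9 trimethylsilyl ether F1. Heating in degassed toluene in a base-washed sealed tube (about 200 °C) should convert it, under the same tether control of C6 and of the alkene geometry, into the trimethylsilyl dienol ether F2. MeLi in THF at 0 °C would cleave the enol silyl ether to the lithium dienolate F3, and acetic acid at −78 °C would protonate it at C8 to give 22.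

Risk 2, step 11. The centre-to-axis transfer may leak (partial syn delivery or equilibration of a copper allenyl species), hydride may be delivered to the wrong alkyne carbon next to the crowded C9, or the allene may be reduced further. Fallback from 16 back to 18: the polarity is reversed, so that C8 receives a proton instead of a hydride. Zerovalent palladium, as Pd(PPh3)4 (cat.), would open the oxirane anti to an allenylpalladium alkoxide; SmI2 (2 equiv, THF) would reduce it to an allenylsamarium species, and t-BuOH would protonate this at C8. This is the known palladium/SmI2 reduction of alkynyl oxiranes to 2,3-dien-1-ols, which is expected to follow the same overall anti course and therefore to give 18 from the same (R)-oxirane. No new compound arises on this way (none F0).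

Risk 3, step 6. Hydrogen uptake at the strained C5=C6 alkene may compete with the directed reduction, or hydrogen may be delivered from the undirected side. Fallback from 7 back to 9: C10 is placed under thermodynamic instead of kinetic control and the catalyst that can touch C5=C6 is avoided. Silylation of 7 (Et3SiCl, imidazole) would give the triethylsilyl-protected exo-methylene enone F4. Copper hydride conjugate reduction with [(Ph3P)CuH]6 in wet benzene attacks only the enone; protonation of the enolate from the open etheno side should give mainly the C10 epimer of 9 F5 (methyl toward the C2–C3 bridge). Equilibration through the C9 enolate (DBU, toluene) should then enrich 9, whose methyl avoids the syn-parallel contact with a C2 hydrogen. Unconverted epimer would be recycled, and retro-aldol is excluded because the C3 oxygen is silylated.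

Further compounds
F1 | step 13 | C9 trimethylsilyl ether of 19 | CC[Si](CC)(CC)O[C@H]1C[C@@H]2C=C[C@@]1(C)[C@@](O[Si](C)(C)C)(C=[C@@]=C(C)CO[Si](c3ccccc3)(c3ccccc3)C(C)(C)C)[C@H]2C
F2 | step 13 | trimethylsilyl dienol ether C9(OSiMe3)=C8–C7=C11 of the cis-decalin | CC[Si](CC)(CC)O[C@H]1C[C@H]2[C@H](C)C(O[Si](C)(C)C)=C/C(=C(/C)CO[Si](c3ccccc3)(c3ccccc3)C(C)(C)C)[C@H]2C=C1C
F3 | step 13 | lithium dienolate of 22 | [Li+].CC[Si](CC)(CC)O[C@H]1C[C@H]2[C@H](C)C([O-])=C/C(=C(/C)CO[Si](c3ccccc3)(c3ccccc3)C(C)(C)C)[C@H]2C=C1C
F0 | step 11 | none | none
F4 | step 6 | C3 triethylsilyl ether of enone 7 | CC[Si](CC)(CC)O[C@H]1C[C@@H]2C=C[C@@]1(C)C(=O)C2=C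
F5 | step 6 | C10 epimer of 9 (C14 methyl toward the C2–C3 bridge) | CC[Si](CC)(CC)O[C@H]1C[C@@H]2C=C[C@@]1(C)C(=O)[C@@H]2C
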